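**Plan**

1. Retrosynthetic cuts, in order: the C10 acetate; C1–C2 and C3=C4 of the enyne (back to a C5 allyl group); then, in one event, the ring O–C6 bond together with C7–Cl and C9–Cl; then O–C12/C13–Br; C7–C8; C12=C13.
2. Forward: 2-deoxy-D-ribose supplies C8–C12, a Wittig reaction adds C13–C15 as a (Z)-alkene, the C8 triflate is joined to pent-1-en-4-yne (C3–C7), and the C9 oxygen closes a 2,5-cis tetrahydrofuran (O–C9…C12) on the bromonium ion; semihydrogenation gives (Z)-C6=C7.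
3. The oxocane is the last ring to arise: Cl+ on C6=C7, the tetrahydrofuran oxygen closes on C6, and chloride opens the bicyclic oxonium ion at C9, so the oxygen moves from C9 to C6 and both chlorines enter at once.
4. Feature that allows this: in the target O–C6 and Cl–C7 are anti across what was a Z-alkene, and the second chlorine sits on C9, 1,4 to the ring oxygen through C7 and C8; a five-membered ether ring O–C9–C10–C11–C12 is hidden inside the eight-membered ring O–C6…C12.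
5. Stereochemistry: C9 and C10 from the sugar (C9 is inverted by chloride); C12/C13 by anti bromoetherification of the Z-alkene under cis-2,5 control of a 2,6-dichlorobenzyl ether; C6/C7 by anti addition on the convex face of the cis-fused oxonium ion; the (E)-enyne by cross-metathesis and Colvin homologation.

Key step: step 11

Remark: C1–C15 are the carbons of the target chain (C1 = alkyne CH, ring oxygen on C6 and C12); TBS = tert-butyldimethylsilyl; Et2SCl·SbCl6 and 2,6-dichlorobenzyl trichloroacetimidate are taken as purchasable reagents.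

Step 1
Reactants: 1 2-deoxy-D-ribose
Product: 2 2-deoxy-D-ribono-1,4-lactone
Conditions: Br2, H2O, rt
Reagents that add atoms: none
Why: Bromine-water oxidation of the aldose hemiacetal should give the 1,4-lactone and leaves the two carbinol centres (future C9 and C10) untouched.

Step 2
Reactants: 2 2-deoxy-D-ribono-1,4-lactone
Product: 3 (4S,5R)-4-(TBS-oxy)-5-[(TBS-oxy)methyl]oxolan-2-one
Conditions: TBSCl, imidazole, DMF, rt
Reagents that add atoms: tert-butyldimethylsilyl chloride CC(C)(C)[Si](C)(C)Cl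
Why: Standard silylation of both hydroxyls; the ring oxygen (future C9 oxygen) stays differentiated from the C8 and C10 oxygens.

Step 3
Reactants: 3 (4S,5R)-4-(TBS-oxy)-5-[(TBS-oxy)methyl]oxolan-2-one
Product: 4 (4S,5R)-4-(TBS-oxy)-5-[(TBS-oxy)methyl]oxolan-2-ol (lactol, both anomers)
Conditions: i-Bu2AlH, CH2Cl2, −78 °C
Reagents that add atoms: none
Why: Partial reduction of a lactone to the lactol; the tetrahedral aluminium alkoxide should be stable at −78 °C.

Step 4
Reactants: 4 (4S,5R)-4-(TBS-oxy)-5-[(TBS-oxy)methyl]oxolan-2-ol; 5 propyltriphenylphosphonium bromide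
Product: 6 (2R,3S,5Z)-1,3-bis(TBS-oxy)oct-5-en-2-ol
Conditions: NaN(SiMe3)2, THF, −78 → 0 °C, cold quench
Reagents that add atoms: none
Why: Z-selective Wittig olefination of the lactol through its open hydroxy aldehyde with the non-stabilised ylide should set (Z)-C12=C13 and free only the C9 hydroxyl, the cold quench limiting 1,2-silyl migration.

Step 5
Reactants: 6 (2R,3S,5Z)-1,3-bis(TBS-oxy)oct-5-en-2-ol
Product: 7 (2R,3S,5Z)-1,3-bis(TBS-oxy)-2-(2,6-dichlorobenzyloxy)oct-5-ene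
Conditions: 2,6-dichlorobenzyl trichloroacetimidate, CF3SO3H (cat.), CH2Cl2/cyclohexane, 0 °C
Reagents that add atoms: 2,6-dichlorobenzyl 2,2,2-trichloroacetimidate N=C(OCc1c(Cl)cccc1Cl)C(Cl)(Cl)Cl
Why: Acid-catalysed imidate benzylation etherifies the C9 hydroxyl without forming the alkoxide that would let the neighbouring silyl groups migrate.

Step 6
Reactants: 7 (2R,3S,5Z)-1,3-bis(TBS-oxy)-2-(2,6-dichlorobenzyloxy)oct-5-ene
Product: 8 (2R,3S,5Z)-3-(TBS-oxy)-2-(2,6-dichlorobenzyloxy)oct-5-en-1-ol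
Conditions: HF·pyridine, pyridine, THF, 0 °C
Reagents that add atoms: none
Why: Buffered HF·pyridine should cleave the primary silyl ether selectively over the secondary one.

Step 7
Reactants: 8 (2R,3S,5Z)-3-(TBS-oxy)-2-(2,6-dichlorobenzyloxy)oct-5-en-1-ol
Product: 9 (2R,3S,5Z)-3-(TBS-oxy)-2-(2,6-dichlorobenzyloxy)oct-5-en-1-yl trifluoromethanesulfonate
Conditions: (CF3SO2)2O, 2,6-lutidine, CH2Cl2, −78 °C
Reagents that add atoms: trifluoromethanesulfonic anhydride O=S(=O)(OS(=O)(=O)C(F)(F)F)C(F)(F)F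
Why: Triflation of the primary alcohol at low temperature gives an electrophile reactive enough for acetylide alkylation next to an ether carbon.

Step 8
Reactants: 9 (2R,3S,5Z)-3-(TBS-oxy)-2-(2,6-dichlorobenzyloxy)oct-5-en-1-yl trifluoromethanesulfonate; 10 pent-1-en-4-yne
Product: 11 (7R,8S,10Z)-8-(TBS-oxy)-7-(2,6-dichlorobenzyloxy)trideca-1,10-dien-4-yne
Conditions: n-BuLi, THF/DMPU, −78 → −20 °C
Reagents that add atoms: none
Why: SN2 alkylation of the lithium acetylide by the primary triflate forms C7–C8 and brings in C3–C7 in one piece.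

Step 9
Reactants: 11 (7R,8S,10Z)-8-(TBS-oxy)-7-(2,6-dichlorobenzyloxy)trideca-1,10-dien-4-yne
Product: 12 (2R,3S,5R)-5-[(1R)-1-bromopropyl]-3-(TBS-oxy)-2-(hex-5-en-2-yn-1-yl)oxolane
Conditions: NBS, MeCN, 0 °C, dark
Reagents that add atoms: N-bromosuccinimide O=C1CCC(=O)N1Br
Why: Bromoetherification with ether participation and dealkylation: the benzylic ether oxygen closes 5-exo on the bromonium ion of the Z-alkene with anti addition (C12–O and C13–Br threo), the O-benzyl oxonium ion with both ring substituents trans to the bulky benzyl group (cis-2,5) is debenzylated by succinimide, and the alkyne and terminal alkene, which lack an internal nucleophile, should not be consumed.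

Step 10
Reactants: 12 (2R,3S,5R)-5-[(1R)-1-bromopropyl]-3-(TBS-oxy)-2-(hex-5-en-2-yn-1-yl)oxolane
Product: 13 (2R,3S,5R)-5-[(1R)-1-bromopropyl]-3-(TBS-oxy)-2-[(2Z)-hexa-2,5-dien-1-yl]oxolane
Conditions: H2 (1 atm), Pd/CaCO3 poisoned with Pb(OAc)2, quinoline, EtOAc, rt
Reagents that add atoms: none
Why: Lindlar semihydrogenation should reduce the alkyne to the (Z)-C6=C7 alkene by syn delivery of hydrogen and leave the terminal alkene and the secondary bromide.

Step 11
Reactants: 13 (2R,3S,5R)-5-[(1R)-1-bromopropyl]-3-(TBS-oxy)-2-[(2Z)-hexa-2,5-dien-1-yl]oxolane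
Product: 15 (2S,3S,5S,6S,8R)-8-[(1R)-1-bromopropyl]-6-(TBS-oxy)-3,5-dichloro-2-(prop-2-en-1-yl)oxocane, via bicyclic oxonium hexachloroantimonate 14 (not isolated)
Conditions: Et2SCl·SbCl6, MeNO2, −25 °C; then n-Bu4NCl, −25 → 0 °C
Reagents that add atoms: chlorodiethylsulfonium hexachloroantimonate CC[S+](Cl)CC.Cl[Sb-](Cl)(Cl)(Cl)(Cl)Cl; tetrabutylammonium chloride CCCC[N+](CCCC)(CCCC)CCCC.[Cl-]
Why: Proposed new method: Et2SCl·SbCl6 should transfer Cl+ to the 1,2-dialkyl (Z)-C6=C7 alkene, the tetrahydrofuran oxygen should open the chloriranium ion at C6 anti to chlorine, and the cis-fused 1-oxoniabicyclo[3.3.0]octane 14, which can persist because SbCl6− is not nucleophilic, should then be opened by added chloride at the ring-fusion carbon C9 with inversion. The closest known reaction types are the halonium-triggered ring expansion of 2-alkenyl tetrahydrofurans to oxocanes with Et2SBr·SbCl5Br (5-exo oxonium closure, internal carbonyl nucleophile) and the 5-endo haloetherification of homoallylic alcohols. The five-membered oxonium ring closes 5-endo (4-exo attack at C7 would give an oxetanium ion), and the eight-membered ring is not closed end to end but appears when the O–C9 bond shared by the two five-membered rings is cut. C6 and C7 follow from anti addition to the Z-alkene on the face that places the C5 chain and the chlorine on the convex side of the bicycle, because the cis C12 bromopropyl group fills the concave side, and C9 follows from SN2 inversion of the sugar-derived C–O centre. The step needs chloride to choose C9 over C6 and C12: C12 carries a branched β-bromide, C6 a β-chlorine and a free side chain, whereas the two carbon substituents of C9 are tied back in rings and its neighbour bears only a weakly withdrawing silyl ether that, unlike an acetate, cannot open the oxonium ion by participation. The terminal alkene should survive because a monosubstituted alkene without an internal nucleophile reacts much more slowly with Cl+ and is trapped only reversibly.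

Step 12
Reactants: 15 (2S,3S,5S,6S,8R)-8-[(1R)-1-bromopropyl]-6-(TBS-oxy)-3,5-dichloro-2-(prop-2-en-1-yl)oxocane; 16 (E)-but-2-enal
Product: 17 (2E)-4-[(2S,3S,5S,6S,8R)-8-[(1R)-1-bromopropyl]-6-(TBS-oxy)-3,5-dichlorooxocan-2-yl]but-2-enal
Conditions: second-generation Grubbs catalyst (cat.), CH2Cl2, 40 °C
Reagents that add atoms: none
Why: Cross-metathesis of the only alkene with excess crotonaldehyde should give the (E)-enal under thermodynamic control.

Step 13
Reactants: 17 (2E)-4-[(2S,3S,5S,6S,8R)-8-[(1R)-1-bromopropyl]-6-(TBS-oxy)-3,5-dichlorooxocan-2-yl]but-2-enal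
Product: 18 (2S,3S,5S,6S,8R)-8-[(1R)-1-bromopropyl]-6-(TBS-oxy)-3,5-dichloro-2-[(2E)-pent-2-en-4-yn-1-yl]oxocane
Conditions: Me3SiCHN2, LiN(i-Pr)2, THF, −78 → 0 °C
Reagents that add atoms: (trimethylsilyl)diazomethane C[Si](C)(C)C=[N+]=[N-]
Why: Colvin rearrangement: lithiated trimethylsilyldiazomethane adds to the aldehyde, loss of LiOSiMe3 and N2 gives the alkylidene carbene, and its 1,2-hydrogen shift gives the terminal alkyne with the (E)-alkene intact.

Step 14
Reactants: 18 (2S,3S,5S,6S,8R)-8-[(1R)-1-bromopropyl]-6-(TBS-oxy)-3,5-dichloro-2-[(2E)-pent-2-en-4-yn-1-yl]oxocane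
Product: 19 (2S,3S,5S,6S,8R)-8-[(1R)-1-bromopropyl]-3,5-dichloro-2-[(2E)-pent-2-en-4-yn-1-yl]oxocan-6-ol
Conditions: HF·pyridine, THF, 0 °C → rt
Reagents that add atoms: none
Why: Acidic fluoride removes the silyl ether without forming the C10 alkoxide that would close an epoxide on the neighbouring C9 chloride.

Step 15
Reactants: 19 (2S,3S,5S,6S,8R)-8-[(1R)-1-bromopropyl]-3,5-dichloro-2-[(2E)-pent-2-en-4-yn-1-yl]oxocan-6-ol
Product: 20 (2S,3S,5S,6S,8R)-8-[(1R)-1-bromopropyl]-3,5-dichloro-2-[(2E)-pent-2-en-4-yn-1-yl]oxocan-6-yl acetate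
Conditions: Ac2O, pyridine, DMAP (cat.), CH2Cl2, 0 °C
Reagents that add atoms: acetic anhydride CC(=O)OC(C)=O
Why: Nucleophile-catalysed acylation of the secondary alcohol with retention at C10 gives the target.

**Compound list**

1 | 2-deoxy-D-ribose, (3S,4R)-3,4,5-trihydroxypentanal | O=CC[C@H](O)[C@H](O)CO | starting material
2 | 2-deoxy-D-ribono-1,4-lactone, (4S,5R)-4-hydroxy-5-(hydroxymethyl)oxolan-2-one | O=C1C[C@H](O)[C@@H](CO)O1 | intermediate
3 | (4S,5R)-4-(tert-butyldimethylsilyloxy)-5-[(tert-butyldimethylsilyloxy)methyl]oxolan-2-one | O=C1C[C@H](O[Si](C)(C)C(C)(C)C)[C@@H](CO[Si](C)(C)C(C)(C)C)O1 | intermediate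
4 | (4S,5R)-4-(tert-butyldimethylsilyloxy)-5-[(tert-butyldimethylsilyloxy)methyl]oxolan-2-ol (both anomers) | OC1C[C@H](O[Si](C)(C)C(C)(C)C)[C@@H](CO[Si](C)(C)C(C)(C)C)O1 | intermediate
5 | propyltriphenylphosphonium bromide | CCC[P+](c1ccccc1)(c1ccccc1)c1ccccc1.[Br-] | starting material
6 | (2R,3S,5Z)-1,3-bis(tert-butyldimethylsilyloxy)oct-5-en-2-ol | CC/C=C\C[C@H](O[Si](C)(C)C(C)(C)C)[C@H](O)CO[Si](C)(C)C(C)(C)C | intermediate
7 | (2R,3S,5Z)-1,3-bis(tert-butyldimethylsilyloxy)-2-(2,6-dichlorobenzyloxy)oct-5-ene | CC/C=C\C[C@H](O[Si](C)(C)C(C)(C)C)[C@H](OCc1c(Cl)cccc1Cl)CO[Si](C)(C)C(C)(C)C | intermediate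
8 | (2R,3S,5Z)-3-(tert-butyldimethylsilyloxy)-2-(2,6-dichlorobenzyloxy)oct-5-en-1-ol | CC/C=C\C[C@H](O[Si](C)(C)C(C)(C)C)[C@H](OCc1c(Cl)cccc1Cl)CO | intermediate
9 | (2R,3S,5Z)-3-(tert-butyldimethylsilyloxy)-2-(2,6-dichlorobenzyloxy)oct-5-en-1-yl trifluoromethanesulfonate | CC/C=C\C[C@H](O[Si](C)(C)C(C)(C)C)[C@H](OCc1c(Cl)cccc1Cl)COS(=O)(=O)C(F)(F)F | intermediate
10 | pent-1-en-4-yne | C#CCC=C | starting material
11 | (7R,8S,10Z)-8-(tert-butyldimethylsilyloxy)-7-(2,6-dichlorobenzyloxy)trideca-1,10-dien-4-yne | CC/C=C\C[C@H](O[Si](C)(C)C(C)(C)C)[C@H](OCc1c(Cl)cccc1Cl)CC#CCC=C | intermediate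
12 | (2R,3S,5R)-5-[(1R)-1-bromopropyl]-3-(tert-butyldimethylsilyloxy)-2-(hex-5-en-2-yn-1-yl)oxolane | C=CCC#CC[C@H]1O[C@@H]([C@H](Br)CC)C[C@@H]1O[Si](C)(C)C(C)(C)C | intermediate
13 | (2R,3S,5R)-5-[(1R)-1-bromopropyl]-3-(tert-butyldimethylsilyloxy)-2-[(2Z)-hexa-2,5-dien-1-yl]oxolane | C=CC/C=C\C[C@H]1O[C@@H]([C@H](Br)CC)C[C@@H]1O[Si](C)(C)C(C)(C)C | intermediate
14 | cis-fused 1-oxoniabicyclo[3.3.0]octane hexachloroantimonate: oxygen bonded to C6, C9 and C12; one ring carries the C6 allyl group and the C7 chlorine (both on the convex face), the other the C10 silyloxy group and the C12 (1R)-1-bromopropyl group | C=CC[C@H]1[C@@H](Cl)C[C@H]2[O+]1[C@H](C[C@@H]2O[Si](C)(C)C(C)(C)C)[C@H](Br)CC.Cl[Sb-](Cl)(Cl)(Cl)(Cl)Cl | intermediate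
15 | (2S,3S,5S,6S,8R)-8-[(1R)-1-bromopropyl]-6-(tert-butyldimethylsilyloxy)-3,5-dichloro-2-(prop-2-en-1-yl)oxocane | C=CC[C@@H]1O[C@@H]([C@H](Br)CC)C[C@H](O[Si](C)(C)C(C)(C)C)[C@@H](Cl)C[C@@H]1Cl | intermediate
16 | (E)-but-2-enal (crotonaldehyde) | C/C=C/C=O | starting material
17 | (2E)-4-[(2S,3S,5S,6S,8R)-8-[(1R)-1-bromopropyl]-6-(tert-butyldimethylsilyloxy)-3,5-dichlorooxocan-2-yl]but-2-enal | O=C/C=C/C[C@@H]1O[C@@H]([C@H](Br)CC)C[C@H](O[Si](C)(C)C(C)(C)C)[C@@H](Cl)C[C@@H]1Cl | intermediate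
18 | (2S,3S,5S,6S,8R)-8-[(1R)-1-bromopropyl]-6-(tert-butyldimethylsilyloxy)-3,5-dichloro-2-[(2E)-pent-2-en-4-yn-1-yl]oxocane | C#C/C=C/C[C@@H]1O[C@@H]([C@H](Br)CC)C[C@H](O[Si](C)(C)C(C)(C)C)[C@@H](Cl)C[C@@H]1Cl | intermediate
19 | (2S,3S,5S,6S,8R)-8-[(1R)-1-bromopropyl]-3,5-dichloro-2-[(2E)-pent-2-en-4-yn-1-yl]oxocan-6-ol | C#C/C=C/C[C@@H]1O[C@@H]([C@H](Br)CC)C[C@H](O)[C@@H](Cl)C[C@@H]1Cl | intermediate
20 | (2S,3S,5S,6S,8R)-8-[(1R)-1-bromopropyl]-3,5-dichloro-2-[(2E)-pent-2-en-4-yn-1-yl]oxocan-6-yl acetate | C#C/C=C/C[C@@H]1O[C@@H]([C@H](Br)CC)C[C@H](OC(C)=O)[C@@H](Cl)C[C@@H]1Cl | target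

Total step count: 15. Longest linear sequence: 15 steps (from 1).

**Steps most likely to fail**

1. Step 11 (proposed new method). Chloride, or the C10 silyl-ether oxygen, may capture the chloriranium ion before the ring oxygen does (plain dichlorination or six-membered ring closure). Chloride may also open the oxonium ion at C6 or C12 instead of C9. Fallback with known chemistry, setting out from 9 and coming back at 15: the oxygen is moved from C9 to C6 in separate operations. Triflate 9 is coupled with CH2=CHMgBr (CuI cat., THF, −40 °C) to (4R,5S,7Z)-5-(tert-butyldimethylsilyloxy)-4-(2,6-dichlorobenzyloxy)deca-1,7-diene F1, which NBS cyclises as in step 9 to (2R,3S,5R)-5-[(1R)-1-bromopropyl]-3-(tert-butyldimethylsilyloxy)-2-(prop-2-en-1-yl)oxolane F2. But-3-enoyl triflate (from but-3-enoyl chloride and AgOTf, CH2Cl2, −78 °C) acylates the ring oxygen, and n-Bu4NCl opens the acyloxonium ion by SN2 at C9 (acylative ether cleavage; C12 is blocked by its branched β-bromide). This should give the open-chain chloro ester (3R,4R,6S,7S)-3-bromo-7-chloro-6-(tert-butyldimethylsilyloxy)dec-9-en-4-yl but-3-enoate F3, with the C9 chloride already inverted and the future C6 attached to oxygen as the ester carbonyl. Ester methylenation and olefin–ester ring closure with Cp2Ti(μ-Cl)(μ-CH2)AlMe2 (completed with second-generation Grubbs catalyst if needed) should give the eight-membered cyclic enol ether F4 (C6=C7). Dimethyldioxirane epoxidation followed by syn hydride delivery from i-Bu2AlH should place hydrogen on C6 and a hydroxyl on C7 trans to the allyl group, giving (2S,3R,5S,6S,8R)-8-[(1R)-1-bromopropyl]-6-(tert-butyldimethylsilyloxy)-5-chloro-2-(prop-2-en-1-yl)oxocan-3-ol F5; the face of epoxidation would have to be established. CCl4/P(n-Oct)3 in toluene (inversion) then converts it into 15.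

2. Step 9. The cis-2,5 (facial) preference of the ether cyclisation may be insufficient, and slow debenzylation may let the bromonium ion revert or be captured elsewhere. Fallback setting out from 3 and coming back at 12: the C12 centre is set by hydride delivery instead of by cyclisation. 2-Ethyl-2-lithio-1,3-dithiane adds to lactone 3 to give the hemiketal (4S,5R)-4-(tert-butyldimethylsilyloxy)-5-[(tert-butyldimethylsilyloxy)methyl]-2-(2-ethyl-1,3-dithian-2-yl)oxolan-2-ol F6. Et3SiH/BF3·OEt2 at −78 °C reduces the derived five-membered oxocarbenium ion by inside attack cis to the C10 silyloxy group, which should give the 2,5-cis C-glycoside (2R,3S,5R)-3-(tert-butyldimethylsilyloxy)-2-[(tert-butyldimethylsilyloxy)methyl]-5-(2-ethyl-1,3-dithian-2-yl)oxolane F7. MeI/CaCO3 in aqueous MeCN unmasks the ethyl ketone 1-[(2R,4S,5R)-4-(tert-butyldimethylsilyloxy)-5-[(tert-butyldimethylsilyloxy)methyl]oxolan-2-yl]propan-1-one F8. Chelation-controlled reduction with Zn(BH4)2 should give the erythro alcohol (1S)-1-[(2R,4S,5R)-4-(tert-butyldimethylsilyloxy)-5-[(tert-butyldimethylsilyloxy)methyl]oxolan-2-yl]propan-1-ol F9, and CBr4/P(n-Oct)3 (inversion) gives (2R,3S,5R)-5-[(1R)-1-bromopropyl]-3-(tert-butyldimethylsilyloxy)-2-[(tert-butyldimethylsilyloxy)methyl]oxolane F10. HF·pyridine frees the primary alcohol [(2R,3S,5R)-5-[(1R)-1-bromopropyl]-3-(tert-butyldimethylsilyloxy)oxolan-2-yl]methanol F11, (CF3SO2)2O/2,6-lutidine gives its trifluoromethanesulfonate F12, and LiC≡CCH2CH=CH2 (from 10 and n-BuLi) gives 12.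

3. Step 13. The strongly basic reagent may cause loss of HCl or HBr from the secondary halides or conjugate addition to the enal. Fallback setting out from 15 and coming back at 18, without strong base: O3 then PPh3 cleaves the allyl group of 15 to 2-[(2S,3S,5S,6S,8R)-8-[(1R)-1-bromopropyl]-6-(tert-butyldimethylsilyloxy)-3,5-dichlorooxocan-2-yl]acetaldehyde F13. Takai olefination (CrCl2, CHI3, THF) should give (2S,3S,5S,6S,8R)-8-[(1R)-1-bromopropyl]-6-(tert-butyldimethylsilyloxy)-3,5-dichloro-2-[(2E)-3-iodoprop-2-en-1-yl]oxocane F14. Stille coupling with tributyl(ethynyl)stannane and Pd(PPh3)4 then gives 18.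

Further compounds
F1 | step 11 | (4R,5S,7Z)-5-(tert-butyldimethylsilyloxy)-4-(2,6-dichlorobenzyloxy)deca-1,7-diene | CC/C=C\C[C@H](O[Si](C)(C)C(C)(C)C)[C@H](OCc1c(Cl)cccc1Cl)CC=C
F2 | step 11 | (2R,3S,5R)-5-[(1R)-1-bromopropyl]-3-(tert-butyldimethylsilyloxy)-2-(prop-2-en-1-yl)oxolane | C=CC[C@H]1O[C@@H]([C@H](Br)CC)C[C@@H]1O[Si](C)(C)C(C)(C)C
F3 | step 11 | (3R,4R,6S,7S)-3-bromo-7-chloro-6-(tert-butyldimethylsilyloxy)dec-9-en-4-yl but-3-enoate | C=CC[C@H](Cl)[C@@H](O[Si](C)(C)C(C)(C)C)C[C@@H](OC(=O)CC=C)[C@H](Br)CC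
F4 | step 11 | eight-membered cyclic enol ether (C6=C7 in the ring) with allyl on C6, (S)-chlorine on C9, (S)-silyloxy on C10 and (1R)-1-bromopropyl on (R)-C12 | C=CC/C1=C/C[C@H](Cl)[C@@H](O[Si](C)(C)C(C)(C)C)C[C@H]([C@H](Br)CC)O1
F5 | step 11 | (2S,3R,5S,6S,8R)-8-[(1R)-1-bromopropyl]-6-(tert-butyldimethylsilyloxy)-5-chloro-2-(prop-2-en-1-yl)oxocan-3-ol | C=CC[C@@H]1O[C@@H]([C@H](Br)CC)C[C@H](O[Si](C)(C)C(C)(C)C)[C@@H](Cl)C[C@H]1O
F6 | step 9 | (4S,5R)-4-(tert-butyldimethylsilyloxy)-5-[(tert-butyldimethylsilyloxy)methyl]-2-(2-ethyl-1,3-dithian-2-yl)oxolan-2-ol | CCC1(SCCCS1)C1(O)C[C@H](O[Si](C)(C)C(C)(C)C)[C@@H](CO[Si](C)(C)C(C)(C)C)O1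
F7 | step 9 | (2R,3S,5R)-3-(tert-butyldimethylsilyloxy)-2-[(tert-butyldimethylsilyloxy)methyl]-5-(2-ethyl-1,3-dithian-2-yl)oxolane | CC(C)(C)[Si](C)(C)OC[C@H]1O[C@@H](C2(CC)SCCCS2)C[C@@H]1O[Si](C)(C)C(C)(C)C
F8 | step 9 | 1-[(2R,4S,5R)-4-(tert-butyldimethylsilyloxy)-5-[(tert-butyldimethylsilyloxy)methyl]oxolan-2-yl]propan-1-one | CC(C)(C)[Si](C)(C)OC[C@H]1O[C@@H](C(=O)CC)C[C@@H]1O[Si](C)(C)C(C)(C)C
F9 | step 9 | (1S)-1-[(2R,4S,5R)-4-(tert-butyldimethylsilyloxy)-5-[(tert-butyldimethylsilyloxy)methyl]oxolan-2-yl]propan-1-ol | CC(C)(C)[Si](C)(C)OC[C@H]1O[C@@H]([C@@H](O)CC)C[C@@H]1O[Si](C)(C)C(C)(C)C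
F10 | step 9 | (2R,3S,5R)-5-[(1R)-1-bromopropyl]-3-(tert-butyldimethylsilyloxy)-2-[(tert-butyldimethylsilyloxy)methyl]oxolane | CC(C)(C)[Si](C)(C)OC[C@H]1O[C@@H]([C@H](Br)CC)C[C@@H]1O[Si](C)(C)C(C)(C)C
F11 | step 9 | [(2R,3S,5R)-5-[(1R)-1-bromopropyl]-3-(tert-butyldimethylsilyloxy)oxolan-2-yl]methanol | OC[C@H]1O[C@@H]([C@H](Br)CC)C[C@@H]1O[Si](C)(C)C(C)(C)C
F12 | step 9 | [(2R,3S,5R)-5-[(1R)-1-bromopropyl]-3-(tert-butyldimethylsilyloxy)oxolan-2-yl]methyl trifluoromethanesulfonate | O=S(=O)(OC[C@H]1O[C@@H]([C@H](Br)CC)C[C@@H]1O[Si](C)(C)C(C)(C)C)C(F)(F)F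
F13 | step 13 | 2-[(2S,3S,5S,6S,8R)-8-[(1R)-1-bromopropyl]-6-(tert-butyldimethylsilyloxy)-3,5-dichlorooxocan-2-yl]acetaldehyde | O=CC[C@@H]1O[C@@H]([C@H](Br)CC)C[C@H](O[Si](C)(C)C(C)(C)C)[C@@H](Cl)C[C@@H]1Cl
F14 | step 13 | (2S,3S,5S,6S,8R)-8-[(1R)-1-bromopropyl]-6-(tert-butyldimethylsilyloxy)-3,5-dichloro-2-[(2E)-3-iodoprop-2-en-1-yl]oxocane | I/C=C/C[C@@H]1O[C@@H]([C@H](Br)CC)C[C@H](O[Si](C)(C)C(C)(C)C)[C@@H](Cl)C[C@@H]1Cl
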